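**Retrosynthetic overview**
- The target comes from a ring-A MOM ether by mild acid solvolysis; the ring B prenyl group comes from C-alkylation of a symmetric 2,4,6-trihydroxybenzoyl ring with prenyl bromide.
- Ring B (the phloroglucinol ring) is built last and de novo, by intramolecular Claisen cyclisation of a methyl 7-aryl-3,5,7-trioxoheptanoate.
- That chain comes from terminal carboxylation of a 1-arylhexane-1,3,5-trione. The trione is made in the key step, an intermolecular Claisen condensation of dilithio pentane-2,4-dione with the ring A methyl benzoate.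
- Ring A is bought intact as 3-hydroxy-2-methylbenzoic acid; its prenyl chain is built by benzylic bromination and Suzuki coupling with a 2-methylprop-1-enyl boronate.
- Ring order: ring A pre-formed (commercial), ring B closed late.

Assumption: the target has no stereocentre and no E/Z-isomeric alkene, so the single compound drawn is made and no stereocontrol is needed.

**Route**

Step 1
Reactants: 1 3-hydroxy-2-methylbenzoic acid
Product: 2 methyl 3-hydroxy-2-methylbenzoate
Conditions: MeOH, H2SO4 (cat.), reflux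
Reagents that add atoms: methanol, CO
Why: Fischer esterification in excess methanol converts the acid to its methyl ester and leaves the phenol untouched.

Step 2
Reactants: 2 methyl 3-hydroxy-2-methylbenzoate
Product: 3 methyl 2-methyl-3-[(triisopropylsilyl)oxy]benzoate
Conditions: TIPSCl, imidazole, DMF, rt
Reagents that add atoms: chlorotriisopropylsilane, CC(C)[Si](Cl)(C(C)C)C(C)C
Why: Imidazole-assisted O-silylation gives a bulky silyl ether that, unlike an acetal, tolerates radical bromination and aqueous base.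

Step 3
Reactants: 3 methyl 2-methyl-3-[(triisopropylsilyl)oxy]benzoate
Product: 4 methyl 2-(bromomethyl)-3-[(triisopropylsilyl)oxy]benzoate
Conditions: NBS (1.05 equiv), AIBN (cat.), PhCF3, 85 °C
Reagents that add atoms: N-bromosuccinimide, O=C1CCC(=O)N1Br
Why: Wohl–Ziegler radical bromination takes the only benzylic C–H position, the ring being deactivated by the ester and shielded by the silyl ether.

Step 4
Reactants: 4 methyl 2-(bromomethyl)-3-[(triisopropylsilyl)oxy]benzoate; 5 4,4,5,5-tetramethyl-2-(2-methylprop-1-en-1-yl)-1,3,2-dioxaborolane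
Product: 6 methyl 2-(3-methylbut-2-en-1-yl)-3-[(triisopropylsilyl)oxy]benzoate
Conditions: Pd(PPh3)4 (5 mol %), K3PO4, THF/H2O (10:1), 65 °C
Reagents that add atoms: none
Why: Suzuki–Miyaura coupling, in which the benzylic bromide adds oxidatively to zerovalent palladium and the alkenyl boronate transfers without allylic transposition, so the prenyl chain is linear by construction.

Step 5
Reactants: 6 methyl 2-(3-methylbut-2-en-1-yl)-3-[(triisopropylsilyl)oxy]benzoate
Product: 7 methyl 3-hydroxy-2-(3-methylbut-2-en-1-yl)benzoate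
Conditions: Bu4NF, AcOH, THF, 0 °C to rt
Reagents that add atoms: none
Why: Fluoride-driven desilylation (Si–F bond formation), buffered with acetic acid, frees the phenol without touching the ester or the alkene.

Step 6
Reactants: 7 methyl 3-hydroxy-2-(3-methylbut-2-en-1-yl)benzoate
Product: 8 methyl 3-(methoxymethoxy)-2-(3-methylbut-2-en-1-yl)benzoate
Conditions: MOMCl, i-Pr2NEt, CH2Cl2, 0 °C to rt
Reagents that add atoms: chloromethyl methyl ether, COCCl
Why: O-alkylation of the phenol gives a MOM acetal that is inert to the polyanion and hydroxide steps that follow.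

Step 7
Reactants: 8 methyl 3-(methoxymethoxy)-2-(3-methylbut-2-en-1-yl)benzoate; 9 pentane-2,4-dione
Product: 11 1-[3-(methoxymethoxy)-2-(3-methylbut-2-en-1-yl)phenyl]hexane-1,3,5-trione, via dilithio acetylacetone 10 (not isolated)
Conditions: 9 (2.2 equiv), LiN(i-Pr)2 (commercial solution, 4.4 equiv), THF, 0 °C; then 8, 0 °C to rt; AcOH quench
Reagents that add atoms: none
Why: Intermolecular Claisen condensation, in which the terminal carbanion of the β-diketone dianion is the most nucleophilic site and acylates at the ester, and deprotonation of the triketone formed makes the step irreversible.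

Step 8
Reactants: 11 1-[3-(methoxymethoxy)-2-(3-methylbut-2-en-1-yl)phenyl]hexane-1,3,5-trione
Product: 13 7-[3-(methoxymethoxy)-2-(3-methylbut-2-en-1-yl)phenyl]-3,5,7-trioxoheptanoic acid, via trilithium trienolate 12 (not isolated)
Conditions: LiN(i-Pr)2 (3.3 equiv), THF, 0 °C; CO2, −78 to 0 °C; cold 1 M HCl to pH 3; used at once
Reagents that add atoms: carbon dioxide, O=C=O
Why: Carboxylation of a polyanion, where the terminal carbanion of the trianion is the least stabilised and is carboxylated regioselectively; the β-keto acid is kept cold to prevent decarboxylation.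

Step 9
Reactants: 13 7-[3-(methoxymethoxy)-2-(3-methylbut-2-en-1-yl)phenyl]-3,5,7-trioxoheptanoic acid
Product: 14 methyl 7-[3-(methoxymethoxy)-2-(3-methylbut-2-en-1-yl)phenyl]-3,5,7-trioxoheptanoate
Conditions: Me3SiCHN2 (1.05 equiv), toluene/MeOH (4:1), 0 °C
Reagents that add atoms: (trimethylsilyl)diazomethane, C[Si](C)(C)C=[N+]=[N-]
Why: Diazoalkane esterification of the carboxylic acid (protonation, then SN2 on the diazonium) is much faster than O-methylation of the enols.

Step 10
Reactants: 14 methyl 7-[3-(methoxymethoxy)-2-(3-methylbut-2-en-1-yl)phenyl]-3,5,7-trioxoheptanoate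
Product: 16 [3-(methoxymethoxy)-2-(3-methylbut-2-en-1-yl)phenyl](2,4,6-trihydroxyphenyl)methanone, via cyclohexane-1,3,5-trione tautomer 15 (not isolated)
Conditions: 2 M aq. KOH, MeOH, rt, Ar; then 2 M HCl, 0 °C
Reagents that add atoms: none
Why: Intramolecular Claisen (Dieckmann-type) condensation, in which the C6 carbanion attacks the ester to close a six-membered trione that aromatises by enolisation; the competing aldol mode is disfavoured by the hindered aryl ketone.

Step 11
Reactants: 16 [3-(methoxymethoxy)-2-(3-methylbut-2-en-1-yl)phenyl](2,4,6-trihydroxyphenyl)methanone; 17 1-bromo-3-methylbut-2-ene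
Product: 18 [3-(methoxymethoxy)-2-(3-methylbut-2-en-1-yl)phenyl][2,4,6-trihydroxy-3-(3-methylbut-2-en-1-yl)phenyl]methanone
Conditions: 17 (1.0 equiv), DBU (1.1 equiv), THF, 0 °C to rt
Reagents that add atoms: none
Why: SN2 C-alkylation of the ambident acylphloroglucinol monoanion, where the two free positions of ring B are equivalent so only one mono-C-prenyl isomer can form.

Step 12
Reactants: 18 [3-(methoxymethoxy)-2-(3-methylbut-2-en-1-yl)phenyl][2,4,6-trihydroxy-3-(3-methylbut-2-en-1-yl)phenyl]methanone
Product: 19 cudraphenone D, [3-hydroxy-2-(3-methylbut-2-en-1-yl)phenyl][2,4,6-trihydroxy-3-(3-methylbut-2-en-1-yl)phenyl]methanone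
Conditions: 3 M aq. HCl/MeOH (1:10), rt to 40 °C
Reagents that add atoms: none
Why: Acid-catalysed acetal solvolysis transfers the methoxymethyl group to methanol under conditions mild enough not to cyclise the ortho-prenyl phenols to chromans.

**Compound list**
1 | 3-hydroxy-2-methylbenzoic acid | Cc1c(O)cccc1C(=O)O | starting material
2 | methyl 3-hydroxy-2-methylbenzoate | COC(=O)c1cccc(O)c1C | intermediate
3 | methyl 2-methyl-3-[(triisopropylsilyl)oxy]benzoate | COC(=O)c1cccc(O[Si](C(C)C)(C(C)C)C(C)C)c1C | intermediate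
4 | methyl 2-(bromomethyl)-3-[(triisopropylsilyl)oxy]benzoate | COC(=O)c1cccc(O[Si](C(C)C)(C(C)C)C(C)C)c1CBr | intermediate
5 | 4,4,5,5-tetramethyl-2-(2-methylprop-1-en-1-yl)-1,3,2-dioxaborolane | CC(C)=CB1OC(C)(C)C(C)(C)O1 | starting material
6 | methyl 2-(3-methylbut-2-en-1-yl)-3-[(triisopropylsilyl)oxy]benzoate | COC(=O)c1cccc(O[Si](C(C)C)(C(C)C)C(C)C)c1CC=C(C)C | intermediate
7 | methyl 3-hydroxy-2-(3-methylbut-2-en-1-yl)benzoate | COC(=O)c1cccc(O)c1CC=C(C)C | intermediate
8 | methyl 3-(methoxymethoxy)-2-(3-methylbut-2-en-1-yl)benzoate | COCOc1cccc(C(=O)OC)c1CC=C(C)C | intermediate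
9 | pentane-2,4-dione (acetylacetone) | CC(=O)CC(C)=O | starting material
10 | dilithio acetylacetone (dianion of 9) | [Li+].[Li+].C=C([O-])C=C(C)[O-] | intermediate
11 | 1-[3-(methoxymethoxy)-2-(3-methylbut-2-en-1-yl)phenyl]hexane-1,3,5-trione | COCOc1cccc(C(=O)CC(=O)CC(C)=O)c1CC=C(C)C | intermediate
12 | trilithium trienolate of 11 | [Li+].[Li+].[Li+].C=C([O-])C=C([O-])C=C([O-])c1cccc(OCOC)c1CC=C(C)C | intermediate
13 | 7-[3-(methoxymethoxy)-2-(3-methylbut-2-en-1-yl)phenyl]-3,5,7-trioxoheptanoic acid | COCOc1cccc(C(=O)CC(=O)CC(=O)CC(=O)O)c1CC=C(C)C | intermediate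
14 | methyl 7-[3-(methoxymethoxy)-2-(3-methylbut-2-en-1-yl)phenyl]-3,5,7-trioxoheptanoate | COCOc1cccc(C(=O)CC(=O)CC(=O)CC(=O)OC)c1CC=C(C)C | intermediate
15 | 2-[3-(methoxymethoxy)-2-(3-methylbut-2-en-1-yl)benzoyl]cyclohexane-1,3,5-trione | COCOc1cccc(C(=O)C2C(=O)CC(=O)CC2=O)c1CC=C(C)C | intermediate
16 | [3-(methoxymethoxy)-2-(3-methylbut-2-en-1-yl)phenyl](2,4,6-trihydroxyphenyl)methanone | COCOc1cccc(C(=O)c2c(O)cc(O)cc2O)c1CC=C(C)C | intermediate
17 | 1-bromo-3-methylbut-2-ene (prenyl bromide) | CC(C)=CCBr | starting material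
18 | [3-(methoxymethoxy)-2-(3-methylbut-2-en-1-yl)phenyl][2,4,6-trihydroxy-3-(3-methylbut-2-en-1-yl)phenyl]methanone | COCOc1cccc(C(=O)c2c(O)cc(O)c(CC=C(C)C)c2O)c1CC=C(C)C | intermediate
19 | cudraphenone D | CC(C)=CCc1c(O)cccc1C(=O)c1c(O)cc(O)c(CC=C(C)C)c1O | target

**Summary**
Total step count: 12. Longest linear sequence: 12 steps (1 to 19); compounds 5, 9 and 17 are bought.

**Steps most likely to fail, with fallbacks**

Step 7 (Claisen condensation on an ortho-substituted, hindered ester). The fallback sets out from compound 8 and comes back at compound 11, replacing acylation by an aldol addition followed by oxidation. Ester 8 is reduced with i-Bu2AlH (CH2Cl2, −78 to 0 °C) to [3-(methoxymethoxy)-2-(3-methylbut-2-en-1-yl)phenyl]methanol F1. This is oxidised with MnO2 (CH2Cl2, rt) to 3-(methoxymethoxy)-2-(3-methylbut-2-en-1-yl)benzaldehyde F2. Intermolecular aldol addition of dilithio acetylacetone 10 to the far more electrophilic aldehyde (THF, −78 °C) gives racemic 6-hydroxy-6-[3-(methoxymethoxy)-2-(3-methylbut-2-en-1-yl)phenyl]hexane-2,4-dione F3. Dess–Martin periodinane (NaHCO3, CH2Cl2, 0 °C) oxidises the benzylic carbinol, which removes the transient stereocentre and gives 11.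

Step 8 (trianion formation, carboxylation, and the decarboxylation-prone β-keto acid 13). The fallback sets out from compound 8 and comes back at compound 16, avoiding both the trianion and the free acid by using a pyrone as a masked triketo acid. Commercial 4-hydroxy-6-methyl-2H-pyran-2-one (triacetic acid lactone, CC1=CC(O)=CC(=O)O1) is converted with LiN(i-Pr)2 (2 equiv per pyrone, THF, −78 °C) into the dilithio dianion of 4-hydroxy-6-methyl-2H-pyran-2-one F4. Its exocyclic carbanion is acylated by ester 8 in a vinylogous Claisen condensation to give 4-hydroxy-6-{2-[3-(methoxymethoxy)-2-(3-methylbut-2-en-1-yl)phenyl]-2-oxoethyl}-2H-pyran-2-one F5. Mg(OMe)2 in MeOH at reflux opens the lactone to the magnesium chelate of 14, which closes by Claisen cyclisation through 15 to 16.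

Step 11 (mono-C-prenylation, where O-alkylation and double alkylation compete). The fallback sets out from compound 16 and comes back at compound 18, delivering the prenyl group through oxygen and a sigmatropic shift. The 4-hydroxyl of ring B is the only one not hydrogen-bonded to the ketone; it is etherified with 3-chloro-3-methylbut-1-yne (CC(C)(Cl)C#C), DBU and catalytic CuCl2 in MeCN at 0 °C to give {2,6-dihydroxy-4-[(2-methylbut-3-yn-2-yl)oxy]phenyl}[3-(methoxymethoxy)-2-(3-methylbut-2-en-1-yl)phenyl]methanone F6. Semi-hydrogenation (H2, Pd/CaCO3 poisoned by Pb(OAc)2, quinoline, EtOAc) leaves the trisubstituted prenyl alkene untouched and gives {2,6-dihydroxy-4-[(2-methylbut-3-en-2-yl)oxy]phenyl}[3-(methoxymethoxy)-2-(3-methylbut-2-en-1-yl)phenyl]methanone F7. Heating in toluene at 110 °C triggers an aromatic Claisen rearrangement to either of the two equivalent ortho positions, giving 3,5-dihydroxy-4-[3-(methoxymethoxy)-2-(3-methylbut-2-en-1-yl)benzoyl]-6-(3-methylbut-2-en-1-yl)cyclohexa-2,4-dien-1-one F8, which tautomerises to 18.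

**Further compounds**
F1 | step 7 | [3-(methoxymethoxy)-2-(3-methylbut-2-en-1-yl)phenyl]methanol | COCOc1cccc(CO)c1CC=C(C)C
F2 | step 7 | 3-(methoxymethoxy)-2-(3-methylbut-2-en-1-yl)benzaldehyde | COCOc1cccc(C=O)c1CC=C(C)C
F3 | step 7 | 6-hydroxy-6-[3-(methoxymethoxy)-2-(3-methylbut-2-en-1-yl)phenyl]hexane-2,4-dione (racemic) | COCOc1cccc(C(O)CC(=O)CC(C)=O)c1CC=C(C)C
F4 | step 8 | dilithio dianion of 4-hydroxy-6-methyl-2H-pyran-2-one | [Li+].[Li+].[CH2-]C1=CC([O-])=CC(=O)O1
F5 | step 8 | 4-hydroxy-6-{2-[3-(methoxymethoxy)-2-(3-methylbut-2-en-1-yl)phenyl]-2-oxoethyl}-2H-pyran-2-one | COCOc1cccc(C(=O)CC2=CC(O)=CC(=O)O2)c1CC=C(C)C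
F6 | step 11 | {2,6-dihydroxy-4-[(2-methylbut-3-yn-2-yl)oxy]phenyl}[3-(methoxymethoxy)-2-(3-methylbut-2-en-1-yl)phenyl]methanone | COCOc1cccc(C(=O)c2c(O)cc(OC(C)(C)C#C)cc2O)c1CC=C(C)C
F7 | step 11 | {2,6-dihydroxy-4-[(2-methylbut-3-en-2-yl)oxy]phenyl}[3-(methoxymethoxy)-2-(3-methylbut-2-en-1-yl)phenyl]methanone | COCOc1cccc(C(=O)c2c(O)cc(OC(C)(C)C=C)cc2O)c1CC=C(C)C
F8 | step 11 | 3,5-dihydroxy-4-[3-(methoxymethoxy)-2-(3-methylbut-2-en-1-yl)benzoyl]-6-(3-methylbut-2-en-1-yl)cyclohexa-2,4-dien-1-one (racemic, transient) | COCOc1cccc(C(=O)C2=C(O)C(CC=C(C)C)C(=O)C=C2O)c1CC=C(C)C
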